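- At 5.00 h the oak run holds 81 % starting material, less than the 89 % in the alder run, and oak was charged with more free catalyst.

| setting | alder | oak | epsilon | gamma | zeta |
|---|---|---|---|---|---|
| starting material | 0.10 M | 0.10 M | 0.10 M | 0.10 M | 0.10 M |
| reagent | 0.15 M | 0.15 M | 0.150 M | 0.150 M | 0.150 M |
| free catalyst | 0.18 mM | 0.27 mM | 0.36 mM | 0.36 mM | 0.36 mM |
| remark | run made earlier | run made earlier |  |  |  |
| time |  |  | 8.0 h | 15 h | 30 h |

| run | time / h | product / % | catalyst intermediate B / % | starting material / % | catalyst intermediate C / % |
|---|---|---|---|---|---|
| alder | 0.417 | 2 | 0 | 98 | 0 |
| alder | 0.833 | 4 | 4 | 98 | 0 |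
| alder | 2.00 | 3 | 2 | 95 | 2 |
| alder | 5.00 | 10 | 2 | 89 | 0 |
| oak | 0.667 | 2 | 0 | 101 | 0 |
| oak | 1.50 | 4 | 0 | 95 | 0 |
| oak | 3.00 | 6 | 1 | 88 | 0 |
| oak | 5.00 | 17 | 0 | 81 | 2 |

(scatter of a reading: 2 percentage points)

- which of these there is most of at the end, counted by the starting material in it, epsilon (catalyst intermediate C / catalyst intermediate B / product / starting material)
- which of these there is most of at the end, counted by the starting material in it, gamma (catalyst intermediate C / catalyst intermediate B / product / starting material)
- which of these there is most of at the end, counted by the starting material in it, zeta (catalyst intermediate C / catalyst intermediate B / product / starting material)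
- final amount of the leader among these, as a percentage of the starting material charged, in epsilon
- final amount of the leader among these, as a percentage of the starting material charged, in gamma
- final amount of the leader among these, as a percentage of the starting material charged, in zeta



- The reckoning here treats the loss of starting material as pseudo-first-order, with a rate constant proportional to the [free catalyst] charged.
- Scaled to 0.36 mM, the alder reading gives 0.0466 h⁻¹ and the oak reading 0.0562 h⁻¹. These rest on single readings at 5.00 h, with losses of 11 percentage points and 19 points and a scatter of 2 points, so their mean, 0.0514 h⁻¹, is a rough estimate of the constant.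
- The crossing time is the time at which [starting material] equals [product], ln(2) over that constant: 13.5 h.
- The charged catalyst is 0.360 % of the starting material, so catalyst intermediates B and C cannot lead, and the race has two runners.
- The curve falls to 66.3 % at 8.0 h, before the crossing, so starting material leads in epsilon.
- It reaches 46.3 % at 15 h, just past the crossing, so product leads in gamma at 53.7 %.
- It reaches 21.4 % at 30 h, so product leads in zeta at 78.6 %.
- If one reagent is used per starting material, the reagent charge exceeds what is needed, starting material is the limiting reagent, and the curve heads toward full conversion.
- The forecast names the same leaders, with starting material at 67 %, product at 53 % and product at 76 %; its product figures for gamma and zeta lie below those reckoned here. Its ground: “The race is between starting material and product”.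
- Epsilon ends with starting material at 64.5 %, gamma with product at 56.2 % and zeta with product at 80.1 %.
- In zeta, starting material stands at 51.5 % at 12 h and 43.6 % at 15.0 h, on either side of the crossing time of 13.5 h.

    reagent + free catalyst → catalyst intermediate A (k = 0.200 M⁻¹ s⁻¹)
    starting material + catalyst intermediate A → catalyst intermediate B (k = 0.0700 M⁻¹ s⁻¹)
    catalyst intermediate B → released group + catalyst intermediate C (k = 0.0300 s⁻¹)
    catalyst intermediate C → free catalyst + product (k = 0.0270 s⁻¹)
    catalyst intermediate B + product → spent catalyst (k = 0.00110 M⁻¹ s⁻¹)

- A neighbour of zeta is charged with 0.25 M starting material, its other charges and time held. The crossing time contains no [starting material], so the reckoning again gives 21.4 % left, but this neighbour holds 53.0 %, and starting material leads. Its spent catalyst stands at 69.9 % of the catalyst charged, more than the 32.7 % in zeta.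

All runs come from a simulation for substances that don't exist, and the scatter is random.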